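Saturday's flask and the epsilon run look nearly the same: equal equivalents of reagent, 35 °C against 41 °C, a concentration twice as high, and a reading at the same 20 min.

| flask | left-handed substrate | right-handed substrate | reagent | temperature | remark | time |
|---|---|---|---|---|---|---|
| epsilon | 0.035 M | 0.035 M | 0.60 equiv | 41 °C | run made earlier |  |
| alpha | 0.052 M | 0.052 M | 0.60 equiv | 55 °C | run made earlier |  |
| Friday's | 0.069 M | 0.069 M | 0.600 equiv | 60 °C |  | 20 min |
| Saturday's | 0.069 M | 0.069 M | 0.600 equiv | 35 °C |  | 20 min |

| run | time / min | left-handed product / % | right-handed product / % | left-handed substrate / % |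
|---|---|---|---|---|
| epsilon | 2.50 | 4.9 | 0 | 46.5 |
| epsilon | 8.00 | 10.0 | 3.0 | 41.2 |
| epsilon | 15.0 | 10.4 | 6.8 | 33.4 |
| epsilon | 20.0 | 12.5 | 10.2 | 29.0 |
| epsilon | 30.0 | 15.1 | 10.2 | 25.4 |
| epsilon | 40.0 | 13.1 | 12.9 | 24.1 |
| epsilon | 50.0 | 14.2 | 14.1 | 24.1 |
| alpha | 3.00 | 9.4 | 4.4 | 36.9 |
| alpha | 6.00 | 11.6 | 10.3 | 29.8 |
| alpha | 8.00 | 12.5 | 8.2 | 28.1 |
| alpha | 12.0 | 12.9 | 13.0 | 25.6 |
| alpha | 15.0 | 13.8 | 13.3 | 23.8 |
| alpha | 20.0 | 14.4 | 12.5 | 22.2 |

(each reading ± 1 percentage point)

- reagent is single-handed; left-handed substrate and right-handed substrate are mirror images of each other, charged as a racemate, each of them at the stated concentration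
- the handed part of reagent does not stay in what it makes, so the products of the two hands are mirror images too

1. which flask leads in share of left-handed product in all that became left-handed product or right-handed product ("all alike" within 1.5 percentage points) (Friday's / Saturday's / all alike)
2. share of left-handed product in all that became left-handed product or right-handed product, Friday's
3. share of left-handed product in all that became left-handed product or right-handed product, Saturday's

The epsilon run reads a share of 55.1 % at that time. Where does Saturday's land? At 2.50 min the epsilon run shows 4.9 % left-handed product and 0 % right-handed product, so you can take right-handed product as coming later, out of left-handed product: racemisation.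

So follow the excess, c(left-handed product) − c(right-handed product), as a fraction of both products. Replace the curve by its mean: product made at a steady pace has a mean age of half the elapsed time, so that fraction is exp(−λt/2). Here λ is the excess-loss constant, the fraction of the excess lost per minute.

Early readings give λ = 0.155 min⁻¹ in the epsilon run and 0.677 min⁻¹ in the alpha run. The same factor per degree gives Saturday's excess-loss constant, 0.0822 min⁻¹, about half the epsilon run's, and 1.15 min⁻¹ for Friday's.

My reckoning for Saturday's is then a share of 72.0 %. Averaging the exponential over steady making gives 74.5 %, so the shortcut costs a few points. For the epsilon run the rule gives 60.6 %, but the share read there is a ratio of two scattered readings, so the gap between them is no measure of the rule's error. For Friday's, λt/2 is 11.5, and the share is 50.0 %.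

The forecast names Saturday's, with 50.3 % for Friday's and 65 % for Saturday's, on the ground that left-handed product “forms first, then racemises”. Its Saturday's figure stands below mine.

The flasks give 50.1 % for Friday's and 71.4 % for Saturday's, so Saturday's leads. In Friday's flask the relaxation half-life of the two products, 0.568 min, is short against 20 min, which is thermodynamic control of the share. The excess-loss constant also tells the pace in Saturday's flask: at 25.8 min the rule gives 67.3 %, down 4.7 percentage points, and the flask has moved 5 points by then.

    reagent + left-handed substrate → left-handed product (k = 0.0250 M⁻¹ s⁻¹, Ea = 46.0 kJ mol⁻¹)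
    left-handed product ⇌ right-handed product (k = 5.60 × 10⁻⁴ s⁻¹, Ea = 99.0 kJ mol⁻¹)
    reagent + right-handed substrate → right-handed product (k = 2.20 × 10⁻⁴ M⁻¹ s⁻¹, Ea = 56.0 kJ mol⁻¹)
    (constants at 35 °C)

Friday's flask held at 35 °C takes the same constant and the same 20 min, so the rule gives 72.0 %. The computed share is 71.4 %.

The runs stem from a simulated flask for an exercise, and the scatter is random.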